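At early times, compare how fast each flask spends reagent, counting one reagent per substrate lost.

the same everywhere: impurity 0.79 mM
- Sunday's: left-handed substrate 0.18 M; right-handed substrate 0.18 M; reagent 0.198 M; free catalyst 2.2 mM; run made earlier
- Tuesday's: left-handed substrate 0.36 M; right-handed substrate 0.36 M; reagent 0.198 M; free catalyst 1.5 mM; run made earlier
- autumn: left-handed substrate 0.18 M; right-handed substrate 0.18 M; reagent 0.198 M; free catalyst 1.5 mM; time 3.0 h
- dawn: left-handed substrate 0.18 M; right-handed substrate 0.18 M; reagent 0.120 M; free catalyst 1.5 mM; time 3.0 h

| run | time / min | right-handed substrate / % | left-handed substrate / % | left-handed product / % |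
|---|---|---|---|---|
| Sunday's | 5.00 | 46.4 | 47.7 | 1.9 |
| Sunday's | 8.00 | 45.2 | 47.2 | 2.7 |
| Sunday's | 12.0 | 43.1 | 45.4 | 4.1 |
| Sunday's | 20.0 | 39.9 | 44.5 | 6.1 |
| Sunday's | 25.0 | 37.7 | 42.8 | 6.6 |
| Sunday's | 40.0 | 32.8 | 40.8 | 9.0 |
| Sunday's | 60.0 | 29.2 | 37.8 | 12.3 |
| Tuesday's | 3.00 | 48.9 | 49.3 | 0.4 |
| Tuesday's | 10.0 | 46.8 | 48.3 | 1.1 |
| Tuesday's | 20.0 | 45.4 | 48.2 | 2.5 |
| Tuesday's | 25.0 | 44.7 | 47.4 | 2.3 |
| Tuesday's | 40.0 | 43.0 | 46.6 | 3.6 |
| Tuesday's | 50.0 | 42.6 | 45.7 | 4.3 |
| Tuesday's | 60.0 | 41.3 | 45.0 | 4.5 |

(standard deviation of a reading: 0.3 percentage points)

- free catalyst is single-handed; left-handed substrate and right-handed substrate are mirror images of each other, charged as a racemate, each of them at the stated concentration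
- an excess is the difference of the two amounts in percent of their sum
- an excess is below zero if the other one leads

- the flask that ends with the higher excess of right-handed substrate over left-handed substrate among what is left of the two, or "neither" when 2 percentage points or less lies between them (autumn / dawn / neither)
- excess of right-handed substrate over left-handed substrate among what is left of the two at the end, autumn
- excess of right-handed substrate over left-handed substrate among what is left of the two at the end, dawn

Turn the substrate first. Tuesday's flask has twice the substrate of Sunday's, and less catalyst. It spends 0.00353 M/min over its first 10.0 min, against 0.00425 M/min for Sunday's over its first 5.00 min. The charges and the time windows both differ, so this pair does not give the effect of the substrate by itself.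

Now the reagent. In Sunday's flask, the fraction left gives nearly the same rate constant through two readings:

0.0167 /min by 20.0 min, 0.0153 /min by 60.0 min

So the reagent sets the order: it decays pseudo-first-order.

Next, the catalyst. I assume the impurity removes catalyst one for one, and that the rate constant follows what remains. That gives the reagent half-life, the time in which the reagent falls to half, for charges up to 0.198 M with 0.18 M of each substrate:

1.50 h for 0.710 mM of remaining catalyst

Tuesday's flask, with the same catalyst and impurity charges as autumn but twice the substrate, shows 1.01 h. So I use my value at Sunday's substrate level, which autumn and dawn share.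

Then time and charge. Both flasks run twice this half-life, leaving 25.1% of the reagent. Turning the reagent charge therefore moves conversion in proportion:

autumn 41.2%, dawn 25.0%

Sunday's last reading gives a selectivity factor of 1.92. Taking the geometric mean of the two fractions left as the overall fraction left, I get:

autumn −16.6%, dawn −9.05%

Dawn stands 7.5 percentage points higher, beyond the margin of 2 points.

The forecast gave −15% for autumn and −9% for dawn, since “dawn is the higher, being less negative”.

The flasks give −17.5% for autumn and −9.70% for dawn, so dawn is higher.

    free catalyst + left-handed substrate ⇌ catalyst intermediate A (K = 17.0 /M, k = 42.0 /M/s)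
    free catalyst + right-handed substrate ⇌ catalyst intermediate B (K = 91.0 /M, k = 24.0 /M/s)
    reagent + catalyst intermediate A → free catalyst + left-handed product (k = 0.370 /M/s)
    reagent + catalyst intermediate B → free catalyst + right-handed product (k = 0.140 /M/s)
    free catalyst ⇌ dormant form (K = 0.360, k = 8.30 × 10⁻⁴ /s)
    free catalyst + impurity → spent catalyst (k = 18.0 /M/s)

In dawn at 0.805 h, catalyst intermediate A falls back 88 times faster than it goes on. Reagent left at the end is 25% in autumn and 25% in dawn, against my 25.1%.

Take a neighbour of dawn charged with 0.048 M of reagent. The half-life stays 1.50 h, so 25.1% remains, conversion is 9.99%, and the excess is −3.32%. The computed flask keeps 25% of its reagent and ends at −3.68%.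

All runs are calculated for an exercise; noise was put on by code.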